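**Plan**
- Cuts: (i) the enol-ether C–O bond of the dihydropyran (tertiary O to C10 of the dibenzo[b,f]oxepine), giving a δ-hydroxy ketone; (ii) C10–C11 and the diaryl ether bond O5–C5a, both in one operation; (iii) C11–CH2, giving an arylacetic enediolate and a terminal epoxide.
- Enabling feature: C11 is the α-carbon of a (2-hydroxyaryl)acetic acid unit of ring A (O5 sits ortho to it), and C10 is an aroyl carbon of ring B whose ortho carbon carries O5. Ring A is therefore carried as a benzofuran-2(3H)-one (lactone O = masked O5, lactone C=O = removable acidifier of C11) and ring B as a 2-fluorobenzoyl chloride.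
- Forward order: the ring A lactone receives the side chain at C11; a one-pot acyl transfer / lactone hydrolysis / SNAr / decarboxylation builds the seven-membered ring; hemiketalisation–dehydration closes the pyran; deprotection follows.
- Stereochemistry: both centres come from nerol. Sharpless epoxidation with L-(+)-tartrate gives the (2S,3R)-epoxide; hydrolysis with inversion at the tertiary carbon gives the (2S,3S)-triol; neither C–O bond is broken afterwards.
- Helpers: allyl ethers on both phenols, TBS on the secondary OH (blocks five-membered closure), TES on the tertiary OH (blocks attack on the lactone).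

Key step: step 13

Remark: 6-hydroxy-1-benzofuran-2(3H)-one (7) is taken as a catalogue compound; it is the lactone of commercial (2,4-dihydroxyphenyl)acetic acid.

**Route**

Step 1
Reactants: 1 nerol, (2Z)-3,7-dimethylocta-2,6-dien-1-ol
Product: 2 [(2S,3R)-3-methyl-3-(4-methylpent-3-en-1-yl)oxiran-2-yl]methanol
Conditions: Ti(OiPr)4 (cat.), L-(+)-diethyl tartrate, t-BuOOH, 4 Å MS, CH2Cl2, –20 °C
Reagents that add atoms: tert-butyl hydroperoxide, CC(C)(C)OO
Why: Sharpless asymmetric epoxidation acts only on the allylic-alcohol double bond, and the L-(+)-tartrate catalyst should deliver oxygen to the face that gives the (2S,3R) cis-epoxide.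

Step 2
Reactants: 2 [(2S,3R)-3-methyl-3-(4-methylpent-3-en-1-yl)oxiran-2-yl]methanol
Product: 3 (2S,3S)-3,7-dimethyloct-6-ene-1,2,3-triol
Conditions: HClO4 (cat.), THF–H2O, 0 °C
Reagents that add atoms: water, O
Why: Acid-catalysed epoxide hydrolysis, in which water attacks the protonated epoxide at the tertiary carbon with inversion (C3 R to S) while C2 keeps its oxygen (S).

Step 3
Reactants: 3 (2S,3S)-3,7-dimethyloct-6-ene-1,2,3-triol
Product: 5 (2S)-6-methyl-2-[(2S)-oxiran-2-yl]hept-5-en-2-ol, via primary tosylate 4 (not isolated)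
Conditions: Bu2SnO (cat.), TsCl, Et3N, CH2Cl2, 0 °C; then K2CO3, MeOH, 0 °C
Reagents that add atoms: none
Why: Tin-catalysed sulfonylation should tosylate only the primary hydroxyl, and the C2 alkoxide then displaces the tosylate (3-exo-tet Williamson closure) without breaking a bond to either stereocentre; the weak base keeps Payne back-rearrangement slow.

Step 4
Reactants: 5 (2S)-6-methyl-2-[(2S)-oxiran-2-yl]hept-5-en-2-ol
Product: 6 triethyl({(2S)-6-methyl-2-[(2S)-oxiran-2-yl]hept-5-en-2-yl}oxy)silane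
Conditions: TESOTf, 2,6-lutidine, CH2Cl2, –78 °C
Reagents that add atoms: triethylsilyl trifluoromethanesulfonate, CC[Si](CC)(CC)OS(=O)(=O)C(F)(F)F
Why: Silyl triflate silylation of a hindered tertiary alcohol at low temperature; the TES ether stops Payne rearrangement in step 9 and intramolecular lactone opening in step 13.

Step 5
Reactants: 7 6-hydroxy-1-benzofuran-2(3H)-one
Product: 8 5-bromo-6-hydroxy-1-benzofuran-2(3H)-one
Conditions: NBS, MeCN, –10 °C to rt, dark
Reagents that add atoms: N-bromosuccinimide, BrN1C(=O)CCC1=O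
Why: Electrophilic aromatic bromination should go ortho to the free phenol at C5, which is also para to the ring oxygen and less hindered than C7 between the two oxygens.

Step 6
Reactants: 8 5-bromo-6-hydroxy-1-benzofuran-2(3H)-one
Product: 9 6-hydroxy-5-(3-methylbut-2-en-1-yl)-1-benzofuran-2(3H)-one
Conditions: Bu3SnCH2CH=CMe2, Pd(PPh3)4 (5 mol%), DMF, 90 °C
Reagents that add atoms: tributyl(3-methylbut-2-en-1-yl)stannane, CCCC[Sn](CCCC)(CCCC)CC=C(C)C
Why: Stille coupling under base-free conditions (zerovalent palladium) spares the enolisable lactone, and reductive elimination at the unsubstituted terminus of the η3-prenyl palladium intermediate should give the linear prenyl group.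

Step 7
Reactants: 9 6-hydroxy-5-(3-methylbut-2-en-1-yl)-1-benzofuran-2(3H)-one
Product: 10 5-(3-methylbut-2-en-1-yl)-6-(prop-2-en-1-yloxy)-1-benzofuran-2(3H)-one
Conditions: allyl alcohol, PPh3, DIAD, THF, 0 °C to rt
Reagents that add atoms: allyl alcohol, C=CCO
Why: Mitsunobu etherification, in which the phenol is the competent pronucleophile while the lactone C3–H is too weak a carbon acid for DIAD/PPh3, so oxygen is allylated without enolate chemistry at C3.

Step 8
Reactants: 10 5-(3-methylbut-2-en-1-yl)-6-(prop-2-en-1-yloxy)-1-benzofuran-2(3H)-one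
Product: 11 [2-hydroxy-5-(3-methylbut-2-en-1-yl)-4-(prop-2-en-1-yloxy)phenyl]acetic acid
Conditions: LiOH, THF–H2O, 0 °C; then cold 1 M HCl to pH 3
Reagents that add atoms: lithium hydroxide, [Li+].[OH-]
Why: Saponification of the strained aryl lactone is fast at 0 °C, and the hydroxy acid is used at once before it relactonises.

Step 9
Reactants: 11 [2-hydroxy-5-(3-methylbut-2-en-1-yl)-4-(prop-2-en-1-yloxy)phenyl]acetic acid; 6 triethyl({(2S)-6-methyl-2-[(2S)-oxiran-2-yl]hept-5-en-2-yl}oxy)silane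
Product: 13 (2RS,4S,5S)-4-[(tert-butyldimethylsilyl)oxy]-2-[2-hydroxy-5-(3-methylbut-2-en-1-yl)-4-(prop-2-en-1-yloxy)phenyl]-5,9-dimethyl-5-[(triethylsilyl)oxy]dec-8-enoic acid, via tris-silyl ester 12 (not isolated)
Conditions: LiN(iPr)2 (3.3 equiv), THF–DMPU, –78 to 0 °C; 6, 0 to 40 °C; then TBSOTf (3.3 equiv), –78 to 0 °C; then K2CO3, MeOH, rt; pH 4 work-up
Reagents that add atoms: tert-butyldimethylsilyl trifluoromethanesulfonate, CC(C)(C)[Si](C)(C)OS(=O)(=O)C(F)(F)F
Why: Creger-type alkylation, in which the lithium enediolate opens the terminal epoxide at its CH2 carbon (SN2, no stereocentre touched, C2 epimers of no consequence); the carboxylate cannot lactonise under base, so the new alkoxide is capped as its TBS ether, and K2CO3/MeOH then removes only the silyl ester and the aryl silyl ether.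

Step 10
Reactants: 13 (2RS,4S,5S)-4-[(tert-butyldimethylsilyl)oxy]-2-[2-hydroxy-5-(3-methylbut-2-en-1-yl)-4-(prop-2-en-1-yloxy)phenyl]-5,9-dimethyl-5-[(triethylsilyl)oxy]dec-8-enoic acid
Product: 14 (3RS)-3-{(2S,3S)-2-[(tert-butyldimethylsilyl)oxy]-3,7-dimethyl-3-[(triethylsilyl)oxy]oct-6-en-1-yl}-5-(3-methylbut-2-en-1-yl)-6-(prop-2-en-1-yloxy)-1-benzofuran-2(3H)-one
Conditions: DCC, CH2Cl2, 0 °C to rt
Reagents that add atoms: none
Why: Carbodiimide lactonisation of a (2-hydroxyaryl)acetic acid (5-exo-trig acyl substitution) restores the benzofuranone, which again masks the ring A phenol and acidifies C3.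

Step 11
Reactants: 15 2-fluoro-4-hydroxybenzoic acid
Product: 17 2-fluoro-4-(prop-2-en-1-yloxy)benzoic acid, via allyl ester 16 (not isolated)
Conditions: allyl bromide (2.3 equiv), K2CO3, DMF, 50 °C; then NaOH, H2O–MeOH, rt; HCl
Reagents that add atoms: allyl bromide, C=CCBr
Why: Williamson O-allylation of phenol and carboxylate, then saponification of the allyl ester in the same pot; the aryl allyl ether is stable to hydroxide.

Step 12
Reactants: 17 2-fluoro-4-(prop-2-en-1-yloxy)benzoic acid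
Product: 18 2-fluoro-4-(prop-2-en-1-yloxy)benzoyl chloride
Conditions: (COCl)2, DMF (cat.), CH2Cl2, 0 °C to rt; concentrate
Reagents that add atoms: oxalyl chloride, ClC(=O)C(Cl)=O
Why: Vilsmeier-catalysed acid chloride formation under neutral conditions with volatile by-products.

Step 13
Reactants: 14 (3RS)-3-{(2S,3S)-2-[(tert-butyldimethylsilyl)oxy]-3,7-dimethyl-3-[(triethylsilyl)oxy]oct-6-en-1-yl}-5-(3-methylbut-2-en-1-yl)-6-(prop-2-en-1-yloxy)-1-benzofuran-2(3H)-one; 18 2-fluoro-4-(prop-2-en-1-yloxy)benzoyl chloride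
Product: 23 (11RS)-11-{(2S,3S)-2-[(tert-butyldimethylsilyl)oxy]-3,7-dimethyl-3-[(triethylsilyl)oxy]oct-6-en-1-yl}-2-(3-methylbut-2-en-1-yl)-3,7-bis(prop-2-en-1-yloxy)dibenzo[b,f]oxepin-10(11H)-one, via enol ester 19 (not isolated), via C-acyl lactone 20 (not isolated), via phenol keto acid 21 (not isolated), via oxepinone acid 22 (not isolated)
Conditions: 18 (1.2 equiv), Et3N, MeCN, 0 °C; DMAP (0.2 equiv), 40 °C; then Cs2CO3, H2O, DMSO, 70 °C; pH 5 work-up
Reagents that add atoms: none
Why: Et3N gives the aromatic enolate of 14, which 18 acylates on oxygen, and DMAP then moves the aroyl group from O to C3 (the Steglich/Black O-to-C acyl shift of O-acylated benzofuranones), making the C10–C11 bond at a quaternary carbon that cannot re-enolise. Aqueous Cs2CO3 should open the strained aryl lactone of 20 faster than it adds to the hindered, electron-rich aryl ketone, releasing the ring A phenoxide ortho to C11 together with a β-keto carboxylate. The phenoxide closes the seven-membered ring by intramolecular SNAr (attack on the trigonal C–F carbon through a Meisenheimer intermediate, fluoride leaving from outside the new ring), and this carbon is activated only by the ortho ketone made in the first stage while the para oxygen stays an allyl ether instead of a deactivating phenoxide; the closest precedents are phenoxide cyclisations onto 2-fluoroaryl ketones and the SNAr/condensation route to dibenzo[b,f]oxepines. The β-keto acid 22 then loses CO2 through the usual six-membered transition state, which removes the temporary lactone carbon. C11 forms as a mixture of epimers, which does not matter because it becomes sp2 in step 14, and the side-chain stereocentres lie two and three bonds from any reacting atom. The step needs C- over O-acylation (thermodynamic under DMAP), lactone over ketone attack by hydroxide, and complete ether formation under base before the pH is lowered, because a free 2-hydroxyaryl ketone would dehydrate to a 2-arylbenzofuran under acid.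

Step 14
Reactants: 23 (11RS)-11-{(2S,3S)-2-[(tert-butyldimethylsilyl)oxy]-3,7-dimethyl-3-[(triethylsilyl)oxy]oct-6-en-1-yl}-2-(3-methylbut-2-en-1-yl)-3,7-bis(prop-2-en-1-yloxy)dibenzo[b,f]oxepin-10(11H)-one
Product: 25 the dibenzo[b,f]oxepine fused across C10=C11 to a 3,4-dihydro-2H-pyran (pyran O on C10, pyran CH2 on C11) with (2S)-methyl, (2S)-(4-methylpent-3-en-1-yl) and (3S)-OTBS on the pyran, 2-prenyl and 3,7-bis(allyloxy) on the arenes, via hydroxy ketone 24 (not isolated)
Conditions: CSA (0.1 equiv), MeOH–CH2Cl2, 0 °C to rt; then PPTS (0.1 equiv), PhMe, 4 Å MS, 60 °C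
Reagents that add atoms: none
Why: Acid should cleave the more labile TES ether but not the hindered secondary TBS ether; the freed tertiary hydroxyl adds to the C10 ketone (6-exo-trig hemiketal) and PPTS with sieves drives elimination through the aryl-stabilised oxocarbenium ion to the enol ether conjugated with both arenes, with both stereocentre C–O bonds retained and the TBS group preventing five-membered closure by the secondary oxygen.

Step 15
Reactants: 25 the TBS-protected bis(allyl) pyrano-fused dibenzo[b,f]oxepine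
Product: 26 the same ring system with free (3S)-OH on the pyran, 2-prenyl and 3,7-bis(allyloxy) on the arenes
Conditions: Bu4NF, THF, rt
Reagents that add atoms: none
Why: Fluoride-mediated desilylation under non-acidic conditions, so the freed secondary hydroxyl cannot re-equilibrate the enol ether to the dihydrofuran isomer.

Step 16
Reactants: 26 the bis(allyl ether) with free secondary alcohol
Product: 27 target: 3,7-dihydroxy-2-(3-methylbut-2-en-1-yl)dibenzo[b,f]oxepine fused across C10=C11 to a 3,4-dihydro-2H-pyran (O on C10, CH2 on C11) carrying (3S)-OH, (2S)-methyl and (2S)-(4-methylpent-3-en-1-yl)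
Conditions: Pd(PPh3)4 (5 mol%), morpholine, THF, rt, degassed
Reagents that add atoms: none
Why: Tsuji–Trost deallylation, in which Pd(PPh3)4 ionises the aryl allyl ethers and morpholine traps the allyl unit, while the trisubstituted alkenes, the enol ether and the free alcohol should be inert.

**Compound list**

1 | nerol, (2Z)-3,7-dimethylocta-2,6-dien-1-ol | CC(C)=CCC/C(C)=C\CO | starting material
2 | [(2S,3R)-3-methyl-3-(4-methylpent-3-en-1-yl)oxiran-2-yl]methanol | OC[C@@H]1O[C@]1(C)CCC=C(C)C | intermediate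
3 | (2S,3S)-3,7-dimethyloct-6-ene-1,2,3-triol | OC[C@H](O)[C@@](C)(O)CCC=C(C)C | intermediate
4 | (2S,3S)-2,3-dihydroxy-3,7-dimethyloct-6-en-1-yl 4-methylbenzenesulfonate | Cc1ccc(cc1)S(=O)(=O)OC[C@H](O)[C@@](C)(O)CCC=C(C)C | intermediate
5 | (2S)-6-methyl-2-[(2S)-oxiran-2-yl]hept-5-en-2-ol | C1O[C@@H]1[C@@](C)(O)CCC=C(C)C | intermediate
6 | triethyl({(2S)-6-methyl-2-[(2S)-oxiran-2-yl]hept-5-en-2-yl}oxy)silane | C1O[C@@H]1[C@@](C)(O[Si](CC)(CC)CC)CCC=C(C)C | intermediate
7 | 6-hydroxy-1-benzofuran-2(3H)-one | O=C1Cc2ccc(O)cc2O1 | starting material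
8 | 5-bromo-6-hydroxy-1-benzofuran-2(3H)-one | O=C1Cc2cc(Br)c(O)cc2O1 | intermediate
9 | 6-hydroxy-5-(3-methylbut-2-en-1-yl)-1-benzofuran-2(3H)-one | O=C1Cc2cc(CC=C(C)C)c(O)cc2O1 | intermediate
10 | 5-(3-methylbut-2-en-1-yl)-6-(prop-2-en-1-yloxy)-1-benzofuran-2(3H)-one | O=C1Cc2cc(CC=C(C)C)c(OCC=C)cc2O1 | intermediate
11 | [2-hydroxy-5-(3-methylbut-2-en-1-yl)-4-(prop-2-en-1-yloxy)phenyl]acetic acid | OC(=O)Cc1cc(CC=C(C)C)c(OCC=C)cc1O | intermediate
12 | tert-butyldimethylsilyl (4S,5S)-4-[(tert-butyldimethylsilyl)oxy]-2-{2-[(tert-butyldimethylsilyl)oxy]-5-(3-methylbut-2-en-1-yl)-4-(prop-2-en-1-yloxy)phenyl}-5,9-dimethyl-5-[(triethylsilyl)oxy]dec-8-enoate | CC(C)(C)[Si](C)(C)OC(=O)C(C[C@H](O[Si](C)(C)C(C)(C)C)[C@@](C)(O[Si](CC)(CC)CC)CCC=C(C)C)c1cc(CC=C(C)C)c(OCC=C)cc1O[Si](C)(C)C(C)(C)C | intermediate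
13 | (2RS,4S,5S)-4-[(tert-butyldimethylsilyl)oxy]-2-[2-hydroxy-5-(3-methylbut-2-en-1-yl)-4-(prop-2-en-1-yloxy)phenyl]-5,9-dimethyl-5-[(triethylsilyl)oxy]dec-8-enoic acid | OC(=O)C(C[C@H](O[Si](C)(C)C(C)(C)C)[C@@](C)(O[Si](CC)(CC)CC)CCC=C(C)C)c1cc(CC=C(C)C)c(OCC=C)cc1O | intermediate
14 | (3RS)-3-{(2S,3S)-2-[(tert-butyldimethylsilyl)oxy]-3,7-dimethyl-3-[(triethylsilyl)oxy]oct-6-en-1-yl}-5-(3-methylbut-2-en-1-yl)-6-(prop-2-en-1-yloxy)-1-benzofuran-2(3H)-one | O=C1Oc2cc(OCC=C)c(CC=C(C)C)cc2C1C[C@H](O[Si](C)(C)C(C)(C)C)[C@@](C)(O[Si](CC)(CC)CC)CCC=C(C)C | intermediate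
15 | 2-fluoro-4-hydroxybenzoic acid | OC(=O)c1ccc(O)cc1F | starting material
16 | prop-2-en-1-yl 2-fluoro-4-(prop-2-en-1-yloxy)benzoate | C=CCOC(=O)c1ccc(OCC=C)cc1F | intermediate
17 | 2-fluoro-4-(prop-2-en-1-yloxy)benzoic acid | OC(=O)c1ccc(OCC=C)cc1F | intermediate
18 | 2-fluoro-4-(prop-2-en-1-yloxy)benzoyl chloride | ClC(=O)c1ccc(OCC=C)cc1F | intermediate
19 | 3-{(2S,3S)-2-[(tert-butyldimethylsilyl)oxy]-3,7-dimethyl-3-[(triethylsilyl)oxy]oct-6-en-1-yl}-5-(3-methylbut-2-en-1-yl)-6-(prop-2-en-1-yloxy)-1-benzofuran-2-yl 2-fluoro-4-(prop-2-en-1-yloxy)benzoate | C=CCOc1ccc(C(=O)Oc2oc3cc(OCC=C)c(CC=C(C)C)cc3c2C[C@H](O[Si](C)(C)C(C)(C)C)[C@@](C)(O[Si](CC)(CC)CC)CCC=C(C)C)c(F)c1 | intermediate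
20 | (3RS)-3-[2-fluoro-4-(prop-2-en-1-yloxy)benzoyl]-3-{(2S,3S)-2-[(tert-butyldimethylsilyl)oxy]-3,7-dimethyl-3-[(triethylsilyl)oxy]oct-6-en-1-yl}-5-(3-methylbut-2-en-1-yl)-6-(prop-2-en-1-yloxy)-1-benzofuran-2(3H)-one | C=CCOc1ccc(C(=O)C2(C[C@H](O[Si](C)(C)C(C)(C)C)[C@@](C)(O[Si](CC)(CC)CC)CCC=C(C)C)C(=O)Oc3cc(OCC=C)c(CC=C(C)C)cc32)c(F)c1 | intermediate
21 | (2RS,4S,5S)-4-[(tert-butyldimethylsilyl)oxy]-2-[2-fluoro-4-(prop-2-en-1-yloxy)benzoyl]-2-[2-hydroxy-5-(3-methylbut-2-en-1-yl)-4-(prop-2-en-1-yloxy)phenyl]-5,9-dimethyl-5-[(triethylsilyl)oxy]dec-8-enoic acid | C=CCOc1ccc(C(=O)C(C[C@H](O[Si](C)(C)C(C)(C)C)[C@@](C)(O[Si](CC)(CC)CC)CCC=C(C)C)(C(O)=O)c2cc(CC=C(C)C)c(OCC=C)cc2O)c(F)c1 | intermediate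
22 | (11RS)-11-{(2S,3S)-2-[(tert-butyldimethylsilyl)oxy]-3,7-dimethyl-3-[(triethylsilyl)oxy]oct-6-en-1-yl}-2-(3-methylbut-2-en-1-yl)-10-oxo-3,7-bis(prop-2-en-1-yloxy)-10,11-dihydrodibenzo[b,f]oxepine-11-carboxylic acid | C=CCOc1ccc2c(c1)Oc1cc(OCC=C)c(CC=C(C)C)cc1C(C[C@H](O[Si](C)(C)C(C)(C)C)[C@@](C)(O[Si](CC)(CC)CC)CCC=C(C)C)(C(O)=O)C2=O | intermediate
23 | (11RS)-11-{(2S,3S)-2-[(tert-butyldimethylsilyl)oxy]-3,7-dimethyl-3-[(triethylsilyl)oxy]oct-6-en-1-yl}-2-(3-methylbut-2-en-1-yl)-3,7-bis(prop-2-en-1-yloxy)dibenzo[b,f]oxepin-10(11H)-one | C=CCOc1ccc2c(c1)Oc1cc(OCC=C)c(CC=C(C)C)cc1C(C[C@H](O[Si](C)(C)C(C)(C)C)[C@@](C)(O[Si](CC)(CC)CC)CCC=C(C)C)C2=O | intermediate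
24 | (11RS)-11-{(2S,3S)-2-[(tert-butyldimethylsilyl)oxy]-3-hydroxy-3,7-dimethyloct-6-en-1-yl}-2-(3-methylbut-2-en-1-yl)-3,7-bis(prop-2-en-1-yloxy)dibenzo[b,f]oxepin-10(11H)-one | C=CCOc1ccc2c(c1)Oc1cc(OCC=C)c(CC=C(C)C)cc1C(C[C@H](O[Si](C)(C)C(C)(C)C)[C@@](C)(O)CCC=C(C)C)C2=O | intermediate
25 | pyrano-fused dibenzo[b,f]oxepine (pyran O on C10, CH2 on C11) with (2S)-methyl, (2S)-(4-methylpent-3-en-1-yl), (3S)-OTBS, 2-prenyl, 3,7-bis(allyloxy) | CC(C)=CCC[C@]1(C)OC2=C(C[C@@H]1O[Si](C)(C)C(C)(C)C)c1cc(CC=C(C)C)c(OCC=C)cc1Oc1cc(OCC=C)ccc12 | intermediate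
26 | the same ring system with free (3S)-OH, 2-prenyl, 3,7-bis(allyloxy) | CC(C)=CCC[C@]1(C)OC2=C(C[C@@H]1O)c1cc(CC=C(C)C)c(OCC=C)cc1Oc1cc(OCC=C)ccc12 | intermediate
27 | target, (2S,3S) on the pyran, 3,7-dihydroxy-2-prenyl on the dibenzo[b,f]oxepine | CC(C)=CCC[C@]1(C)OC2=C(C[C@@H]1O)c1cc(CC=C(C)C)c(O)cc1Oc1cc(O)ccc12 | target

**Count and risks**

Total step count: 16. Longest linear sequence: 10 steps (7 to 27 through steps 5–10 and 13–16; equally 1 to 27 through steps 1–4, 9, 10 and 13–16).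

Steps most likely to fail:

1. Step 13. The acyl shift to the crowded C3 may stall, hydroxide may cleave the aroyl group from 20 by retro-Claisen instead of opening the lactone, the silyl ethers may be lost to the fluoride released, or the ether closure may lag behind decarboxylation. Fallback, with the ether made first and the C–C bond second: acid 17 is methylated (MeI, K2CO3, DMF) to methyl 2-fluoro-4-(prop-2-en-1-yloxy)benzoate F1. The dicesium salt of hydroxy acid 13 is arylated by F1 (Cs2CO3, DMSO, 100 °C, ester-activated SNAr) to the diaryl ether acid F2. The enediolate of F2 (LiN(SiMe3)2, 3.2 equiv, THF, –40 to 0 °C) undergoes intramolecular Claisen condensation on the methyl ester, and acid work-up with loss of CO2 returns to ketone 23.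

2. Step 9. The triply charged enediolate, with a phenoxide on the same ring, may form or dissolve poorly and may act as a base on the epoxide instead of opening it. Fallback through a protecting-group detour: acid 11 is silylated (TBSCl, imidazole, DMF; aqueous K2CO3 work-up cleaves only the silyl ester) to {2-[(tert-butyldimethylsilyl)oxy]-5-(3-methylbut-2-en-1-yl)-4-(prop-2-en-1-yloxy)phenyl}acetic acid F3. Its ordinary dianion (LiN(iPr)2, 2.2 equiv, THF, 0 °C) opens epoxide 6, and TBSOTf gives the same tris-silyl intermediate 12. K2CO3/MeOH then returns to 13.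

3. Step 14. Desilylation may not discriminate between TES and TBS, which would let the secondary oxygen close the five-membered ring, and the acid may touch the alkenes. Fallback with isolation and base-compatible dehydration: from 23, buffered HF·pyridine (pyridine, THF, 0 °C) removes only the TES group and the tertiary alcohol closes onto the ketone to give the cyclic hemiketal F4. F4 is isolated and dehydrated under non-acidic conditions with Martin sulfurane, Ph2S[OC(CF3)2Ph]2 (CH2Cl2, 0 °C), returning to 25.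

Further compounds
F1 | step 13 | methyl 2-fluoro-4-(prop-2-en-1-yloxy)benzoate | COC(=O)c1ccc(OCC=C)cc1F
F2 | step 13 | (2RS,4S,5S)-4-[(tert-butyldimethylsilyl)oxy]-2-{2-[2-(methoxycarbonyl)-5-(prop-2-en-1-yloxy)phenoxy]-5-(3-methylbut-2-en-1-yl)-4-(prop-2-en-1-yloxy)phenyl}-5,9-dimethyl-5-[(triethylsilyl)oxy]dec-8-enoic acid | COC(=O)c1ccc(OCC=C)cc1Oc1cc(OCC=C)c(CC=C(C)C)cc1C(C[C@H](O[Si](C)(C)C(C)(C)C)[C@@](C)(O[Si](CC)(CC)CC)CCC=C(C)C)C(O)=O
F3 | step 9 | {2-[(tert-butyldimethylsilyl)oxy]-5-(3-methylbut-2-en-1-yl)-4-(prop-2-en-1-yloxy)phenyl}acetic acid | OC(=O)Cc1cc(CC=C(C)C)c(OCC=C)cc1O[Si](C)(C)C(C)(C)C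
F4 | step 14 | cyclic hemiketal of 24 (tertiary oxygen added to the C10 carbonyl; C10 bears OH; (3S)-OTBS, (2S)-methyl, (2S)-(4-methylpent-3-en-1-yl) on the tetrahydropyran) | C=CCOc1ccc2c(c1)Oc1cc(OCC=C)c(CC=C(C)C)cc1C1C[C@H](O[Si](C)(C)C(C)(C)C)[C@](C)(CCC=C(C)C)OC21O
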